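## Retrosynthetic overview

1. Numbering: A is the 7-hydroxy-5-(2-oxopropyl)chromone half, B is the 2-isopropyl-8-methoxychromone half, and L is the CH2 between A-C2 and B-C5. Chromone numbering is used in both halves.
2. Feature used: the carbocycle of A (C4a-C5-C6-C7-C8-C8a) is a resorcinol with O on C7 and C8a, the C4 acyl carbon on C4a and a carbon chain on C5. An ynone (C4=O, C4a≡C5) and a 1,1,3-trioxygenated butadiene (C8a, C8, C7, C6) give this 2,4-dioxygenated 6-alkylaryl ketone pattern in one regiodefined [4+2]/aromatisation.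
3. Disconnections: (a) O1-C2 of A, by cyclodehydration of the o-hydroxyaryl 1,3-diketone, with the A-C2 and side-chain ketones kept as dioxolanes until then. (b) C5-C6 and C4a-C8a of A, by Diels-Alder benzannulation. (c) C4-C4a of A, from a Weinreb amide and a lithium acetylide.
4. The amide comes from 2-bromoisovanillin: Br is replaced by the acyl carbon B-C4, OH becomes B-O1 and CHO becomes L. Wittig homologation adds A-C2, and a Roskamp reaction adds A-C3 and A-C4.
5. Ring order: pyranone ring of B, then benzene ring of A, then pyranone ring of A.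

Key step: step 16

Remark: the target has no stereocentre. All 2-methoxyvinyl compounds are carried as E/Z mixtures and the enaminone geometry is left open, because these double bonds disappear later.

## Route

Step 1
Reactants: 1 2-bromo-3-hydroxy-4-methoxybenzaldehyde (2-bromoisovanillin)
Product: 2 3-(allyloxy)-2-bromo-4-methoxybenzaldehyde
Conditions: allyl bromide, K2CO3, DMF, rt
Reagents that add atoms: allyl bromide, C=CCBr
Why: Williamson O-alkylation of the only acidic OH, with allyl chosen because it survives the ylide and n-BuLi and can later be removed under neutral conditions that spare an acid-labile enol ether.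

Step 2
Reactants: 2 3-(allyloxy)-2-bromo-4-methoxybenzaldehyde
Product: 3 2-(allyloxy)-3-bromo-1-methoxy-4-(2-methoxyvinyl)benzene (E/Z mixture)
Conditions: MeOCH2PPh3Cl, KOt-Bu, THF, 0 °C → rt
Reagents that add atoms: (methoxymethyl)triphenylphosphonium chloride, COC[P+](c1ccccc1)(c1ccccc1)c1ccccc1.[Cl-]
Why: Wittig methoxymethylenation makes the aldehyde carbon the future L and adds the future A-C2 as an enol ether that tolerates organolithium reagents.

Step 3
Reactants: 4 3-methylbut-1-yne
Product: 6 N-methoxy-N,4-dimethylpent-2-ynamide, via lithium 3-methylbut-1-ynide 5 (not isolated)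
Conditions: n-BuLi, THF, −78 °C; then ClC(O)N(OMe)Me, −78 → 0 °C
Reagents that add atoms: N-methoxy-N-methylcarbamoyl chloride, CON(C)C(=O)Cl
Why: Deprotonation of the terminal alkyne and acylation of the acetylide by the carbamoyl chloride is the standard one-step entry to alkynyl Weinreb amides.

Step 4
Reactants: 3 2-(allyloxy)-3-bromo-1-methoxy-4-(2-methoxyvinyl)benzene; 6 N-methoxy-N,4-dimethylpent-2-ynamide
Product: 8 1-[2-(allyloxy)-3-methoxy-6-(2-methoxyvinyl)phenyl]-4-methylpent-2-yn-1-one, via aryllithium 7 (not isolated)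
Conditions: 3, n-BuLi, THF, −78 °C; then 6, −78 → −40 °C; AcOH/THF quench at −78 °C
Reagents that add atoms: none
Why: Bromine-lithium exchange at −78 °C outruns any attack on the allyl or vinyl ether, and the aryllithium adds only once because the chelated tetrahedral adduct collapses only on the cold acid quench (Weinreb ketone synthesis).

Step 5
Reactants: 8 1-[2-(allyloxy)-3-methoxy-6-(2-methoxyvinyl)phenyl]-4-methylpent-2-yn-1-one
Product: 11 2-isopropyl-8-methoxy-5-(2-methoxyvinyl)-4H-chromen-4-one, via O-allyl morpholino enaminone 9 (not isolated), via free-phenol morpholino enaminone 10 (not isolated)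
Conditions: morpholine (4 equiv), THF, rt; then Pd(PPh3)4 (3 mol %), rt; then AcOH, 50 °C
Reagents that add atoms: none
Why: Aza-Michael addition first turns the ynone into an enaminone (so PPh3 cannot isomerise it and 5-exo aurone closure is excluded), Tsuji-Trost deallylation by zerovalent palladium with morpholine as allyl acceptor then frees the phenol, and addition-elimination at the enaminone β-carbon closes the pyranone ring of B, all without hydrolysing the styryl enol ether, so no aldehyde is present while a nucleophilic enaminone carbon could condense with it to a naphthalene.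

Step 6
Reactants: 11 2-isopropyl-8-methoxy-5-(2-methoxyvinyl)-4H-chromen-4-one
Product: 12 2-(2-isopropyl-8-methoxy-4-oxo-4H-chromen-5-yl)acetaldehyde
Conditions: 3 M aq. HCl, THF, 50 °C
Reagents that add atoms: water, O
Why: Acid hydrolysis of the enol ether (C-protonation, hemiacetal collapse) releases the arylacetaldehyde only after the acid-stable chromone is in place, and the aldehyde is used at once because arylacetaldehydes enolise and autoxidise.

Step 7
Reactants: 12 2-(2-isopropyl-8-methoxy-4-oxo-4H-chromen-5-yl)acetaldehyde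
Product: 13 ethyl 4-(2-isopropyl-8-methoxy-4-oxo-4H-chromen-5-yl)-3-oxobutanoate
Conditions: N2CHCO2Et, SnCl2 (20 mol %), CH2Cl2, rt
Reagents that add atoms: ethyl diazoacetate, CCOC(=O)C=[N+]=[N-]
Why: In the Roskamp reaction, SnCl2-catalysed addition of the diazo ester to the aldehyde, a 1,2-hydride shift and loss of N2 give the β-keto ester directly and add A-C3 and A-C4.

Step 8
Reactants: 13 ethyl 4-(2-isopropyl-8-methoxy-4-oxo-4H-chromen-5-yl)-3-oxobutanoate
Product: 14 ethyl 2-{2-[(2-isopropyl-8-methoxy-4-oxo-4H-chromen-5-yl)methyl]-1,3-dioxolan-2-yl}acetate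
Conditions: HOCH2CH2OH, p-TsOH·H2O (5 mol %), benzene, reflux, Dean-Stark
Reagents that add atoms: ethylene glycol, OCCO
Why: Acid-catalysed ketalisation with azeotropic removal of water is routine for β-keto esters, and the vinylogous-ester carbonyl of the chromone does not ketalise.

Step 9
Reactants: 14 ethyl 2-{2-[(2-isopropyl-8-methoxy-4-oxo-4H-chromen-5-yl)methyl]-1,3-dioxolan-2-yl}acetate
Product: 15 2-{2-[(2-isopropyl-8-methoxy-4-oxo-4H-chromen-5-yl)methyl]-1,3-dioxolan-2-yl}-N-methoxy-N-methylacetamide
Conditions: MeNH(OMe)·HCl, i-PrMgCl, THF, −20 → 0 °C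
Reagents that add atoms: N,O-dimethylhydroxylamine hydrochloride, CNOC.Cl
Why: Ester aminolysis by the chloromagnesium amide at low temperature is established for β,β-ethylenedioxy esters, and this weakly basic, hindered amide should neither trigger β-elimination of the dioxolane nor add to C2 of the 2-isopropylchromone.

Step 10
Reactants: 16 ethyl 2-(2-methyl-1,3-dioxolan-2-yl)acetate
Product: 17 2-(2-methyl-1,3-dioxolan-2-yl)acetaldehyde
Conditions: i-Bu2AlH, CH2Cl2, −78 °C; aq. potassium sodium tartrate
Reagents that add atoms: none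
Why: Partial ester reduction at −78 °C stops at the aluminium hemiacetal, which gives the aldehyde on work-up.

Step 11
Reactants: 17 2-(2-methyl-1,3-dioxolan-2-yl)acetaldehyde
Product: 18 2-methyl-2-(prop-2-yn-1-yl)-1,3-dioxolane
Conditions: MeC(O)C(N2)P(O)(OMe)2, K2CO3, MeOH, 0 °C → rt
Reagents that add atoms: dimethyl (1-diazo-2-oxopropyl)phosphonate, CC(=O)C(=[N+]=[N-])P(=O)(OC)OC
Why: Ohira-Bestmann homologation converts CHO into C≡CH under mild carbonate conditions with the ketal already in place, so free pent-4-yn-2-one, which drifts to the allenyl ketone, is never handled.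

Step 12
Reactants: 18 2-methyl-2-(prop-2-yn-1-yl)-1,3-dioxolane; 15 2-{2-[(2-isopropyl-8-methoxy-4-oxo-4H-chromen-5-yl)methyl]-1,3-dioxolan-2-yl}-N-methoxy-N-methylacetamide
Product: 20 1-{2-[(2-isopropyl-8-methoxy-4-oxo-4H-chromen-5-yl)methyl]-1,3-dioxolan-2-yl}-5-(2-methyl-1,3-dioxolan-2-yl)pent-3-yn-2-one, via lithium acetylide 19 (not isolated)
Conditions: 18, n-BuLi, THF, −78 °C; then 15, −78 → −10 °C; AcOH/THF quench at −78 °C
Reagents that add atoms: none
Why: In this Weinreb ketone synthesis the chelated adduct prevents over-addition, the amide carbonyl is more accessible than the chromone C4 carbonyl (a vinylogous ester shielded by the peri substituent), and the cold acid quench avoids base-induced isomerisation of the skipped ynone.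

Step 13
Reactants: 21 acetyl chloride; 22 1,1-dichloroethene
Product: 24 4,4-dichlorobut-3-en-2-one, via 4,4,4-trichlorobutan-2-one 23 (not isolated)
Conditions: AlCl3, CH2Cl2, 0 °C → rt; ice water; distillation (−HCl)
Reagents that add atoms: none
Why: Friedel-Crafts-type acylation of the alkene by the acylium ion with chloride capture, followed by loss of HCl on distillation, gives the conjugated β,β-dichloroenone.

Step 14
Reactants: 24 4,4-dichlorobut-3-en-2-one
Product: 25 4,4-dimethoxybut-3-en-2-one
Conditions: NaOMe, MeOH, 0 °C → reflux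
Reagents that add atoms: sodium methoxide, [Na+].[O-]C
Why: Two successive addition-elimination reactions of methoxide at the β-carbon of the enone replace both chlorides.

Step 15
Reactants: 25 4,4-dimethoxybut-3-en-2-one
Product: 26 1,1-dimethoxy-3-(trimethylsilyloxy)buta-1,3-diene
Conditions: Me3SiCl, Et3N, ZnCl2 (cat.), benzene, 40 °C
Reagents that add atoms: chlorotrimethylsilane, C[Si](C)(C)Cl
Why: Soft enolisation and O-silylation of the methyl ketone, its only enolisable position, gives the 2-silyloxydiene in the way related 1-alkoxy-3-silyloxybutadienes are made.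

Step 16
Reactants: 20 1-{2-[(2-isopropyl-8-methoxy-4-oxo-4H-chromen-5-yl)methyl]-1,3-dioxolan-2-yl}-5-(2-methyl-1,3-dioxolan-2-yl)pent-3-yn-2-one; 26 1,1-dimethoxy-3-(trimethylsilyloxy)buta-1,3-diene
Product: 29 1-{4-hydroxy-2-methoxy-6-[(2-methyl-1,3-dioxolan-2-yl)methyl]phenyl}-2-{2-[(2-isopropyl-8-methoxy-4-oxo-4H-chromen-5-yl)methyl]-1,3-dioxolan-2-yl}ethan-1-one, via cyclohexa-1,4-diene cycloadduct 27 (not isolated), via aryl trimethylsilyl ether 28 (not isolated)
Conditions: 26 (3 equiv), toluene, sealed tube, 110 °C; then MeOH, rt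
Reagents that add atoms: none
Why: This is a thermal normal-electron-demand Diels-Alder reaction of an alkynyl ketone with a 1,1-dialkoxy-3-silyloxybutadiene, the known resorcinol benzannulation of alkynoates and alkynones. All three oxygen donors of 26 push electron density to its CH2 terminus (future C6), which bonds to the electrophilic β-carbon C5 of the ynone, while the ketene-acetal carbon (future C8a) bonds to C4a, so one asynchronous concerted intermolecular [4+2] closure builds the six-membered carbocycle of 27. A 1,4-elimination of methanol (OMe from C8a, H from C6) aromatises 27 to 28 and makes the sequence irreversible, and methanolysis of the labile aryl O-Si bond frees the C7 phenol. No stereocentre is created, since C8a of 27 carries two identical methoxy groups and C6 is a CH2. The step needs regioselectivity, which the matched polarisation of the two partners secures, and chemoselectivity, which is secured because the other two ketones are dioxolanes and the C2=C3 bond of chromone B is a donor-substituted trisubstituted enone that is inert to electron-rich dienes. Excess diene also takes up the liberated methanol, so it should not add to unreacted ynone.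

Step 17
Reactants: 29 1-{4-hydroxy-2-methoxy-6-[(2-methyl-1,3-dioxolan-2-yl)methyl]phenyl}-2-{2-[(2-isopropyl-8-methoxy-4-oxo-4H-chromen-5-yl)methyl]-1,3-dioxolan-2-yl}ethan-1-one
Product: 31 7-hydroxy-2-[(2-isopropyl-8-methoxy-4-oxo-4H-chromen-5-yl)methyl]-5-(2-oxopropyl)-4H-chromen-4-one (CNP0592286.0), via open-chain triketone 30 (not isolated)
Conditions: BCl3 (5 equiv), CH2Cl2, −78 → −20 °C; then THF-H2O, −20 °C → rt; pH 7 phosphate buffer
Reagents that add atoms: water, O
Why: Chelation-directed BCl3 cleavage removes only the methyl ether ortho to the aryl ketone (the 8-OMe of B has no neighbouring carbonyl), and because BCl3 will also open dioxolanes no attempt is made to keep them, so the dilute aqueous acid formed on quenching completes their hydrolysis and the o-hydroxyaryl 1,3-diketone 30 closes by hemiketalisation at A-C2 and dehydration (classical chromone cyclodehydration).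

## Compound list

1 | 2-bromo-3-hydroxy-4-methoxybenzaldehyde (2-bromoisovanillin) | COc1ccc(C=O)c(Br)c1O | starting material
2 | 3-(allyloxy)-2-bromo-4-methoxybenzaldehyde | C=CCOc1c(OC)ccc(C=O)c1Br | intermediate
3 | 2-(allyloxy)-3-bromo-1-methoxy-4-(2-methoxyvinyl)benzene (E/Z) | C=CCOc1c(OC)ccc(C=COC)c1Br | intermediate
4 | 3-methylbut-1-yne | C#CC(C)C | starting material
5 | lithium 3-methylbut-1-ynide | [Li]C#CC(C)C | intermediate
6 | N-methoxy-N,4-dimethylpent-2-ynamide | CC(C)C#CC(=O)N(C)OC | intermediate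
7 | [2-(allyloxy)-3-methoxy-6-(2-methoxyvinyl)phenyl]lithium | [Li]c1c(C=COC)ccc(OC)c1OCC=C | intermediate
8 | 1-[2-(allyloxy)-3-methoxy-6-(2-methoxyvinyl)phenyl]-4-methylpent-2-yn-1-one | C=CCOc1c(OC)ccc(C=COC)c1C(=O)C#CC(C)C | intermediate
9 | 1-[2-(allyloxy)-3-methoxy-6-(2-methoxyvinyl)phenyl]-4-methyl-3-(morpholin-4-yl)pent-2-en-1-one | C=CCOc1c(OC)ccc(C=COC)c1C(=O)C=C(C(C)C)N1CCOCC1 | intermediate
10 | 1-[2-hydroxy-3-methoxy-6-(2-methoxyvinyl)phenyl]-4-methyl-3-(morpholin-4-yl)pent-2-en-1-one | COC=Cc1ccc(OC)c(O)c1C(=O)C=C(C(C)C)N1CCOCC1 | intermediate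
11 | 2-isopropyl-8-methoxy-5-(2-methoxyvinyl)-4H-chromen-4-one (E/Z) | COC=Cc1ccc(OC)c2oc(C(C)C)cc(=O)c12 | intermediate
12 | 2-(2-isopropyl-8-methoxy-4-oxo-4H-chromen-5-yl)acetaldehyde | COc1ccc(CC=O)c2c(=O)cc(C(C)C)oc12 | intermediate
13 | ethyl 4-(2-isopropyl-8-methoxy-4-oxo-4H-chromen-5-yl)-3-oxobutanoate | CCOC(=O)CC(=O)Cc1ccc(OC)c2oc(C(C)C)cc(=O)c12 | intermediate
14 | ethyl 2-{2-[(2-isopropyl-8-methoxy-4-oxo-4H-chromen-5-yl)methyl]-1,3-dioxolan-2-yl}acetate | CCOC(=O)CC1(Cc2ccc(OC)c3oc(C(C)C)cc(=O)c23)OCCO1 | intermediate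
15 | 2-{2-[(2-isopropyl-8-methoxy-4-oxo-4H-chromen-5-yl)methyl]-1,3-dioxolan-2-yl}-N-methoxy-N-methylacetamide | CON(C)C(=O)CC1(Cc2ccc(OC)c3oc(C(C)C)cc(=O)c23)OCCO1 | intermediate
16 | ethyl 2-(2-methyl-1,3-dioxolan-2-yl)acetate | CCOC(=O)CC1(C)OCCO1 | starting material
17 | 2-(2-methyl-1,3-dioxolan-2-yl)acetaldehyde | O=CCC1(C)OCCO1 | intermediate
18 | 2-methyl-2-(prop-2-yn-1-yl)-1,3-dioxolane | C#CCC1(C)OCCO1 | intermediate
19 | lithium acetylide of 18 | [Li]C#CCC1(C)OCCO1 | intermediate
20 | 1-{2-[(2-isopropyl-8-methoxy-4-oxo-4H-chromen-5-yl)methyl]-1,3-dioxolan-2-yl}-5-(2-methyl-1,3-dioxolan-2-yl)pent-3-yn-2-one | COc1ccc(CC2(CC(=O)C#CCC3(C)OCCO3)OCCO2)c2c(=O)cc(C(C)C)oc12 | intermediate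
21 | acetyl chloride | CC(=O)Cl | starting material
22 | 1,1-dichloroethene | C=C(Cl)Cl | starting material
23 | 4,4,4-trichlorobutan-2-one | CC(=O)CC(Cl)(Cl)Cl | intermediate
24 | 4,4-dichlorobut-3-en-2-one | CC(=O)C=C(Cl)Cl | intermediate
25 | 4,4-dimethoxybut-3-en-2-one | CC(=O)C=C(OC)OC | intermediate
26 | 1,1-dimethoxy-3-(trimethylsilyloxy)buta-1,3-diene | C=C(O[Si](C)(C)C)C=C(OC)OC | intermediate
27 | 6,6-dimethoxy-4-(trimethylsilyloxy)cyclohexa-1,4-diene cycloadduct (acyl on C1, ketal-bearing CH2 on C2) | COC1(OC)C=C(O[Si](C)(C)C)CC(CC2(C)OCCO2)=C1C(=O)CC1(Cc2ccc(OC)c3oc(C(C)C)cc(=O)c23)OCCO1 | intermediate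
28 | O-trimethylsilyl ether of 29 | COc1cc(O[Si](C)(C)C)cc(CC2(C)OCCO2)c1C(=O)CC1(Cc2ccc(OC)c3oc(C(C)C)cc(=O)c23)OCCO1 | intermediate
29 | 1-{4-hydroxy-2-methoxy-6-[(2-methyl-1,3-dioxolan-2-yl)methyl]phenyl}-2-{2-[(2-isopropyl-8-methoxy-4-oxo-4H-chromen-5-yl)methyl]-1,3-dioxolan-2-yl}ethan-1-one | COc1cc(O)cc(CC2(C)OCCO2)c1C(=O)CC1(Cc2ccc(OC)c3oc(C(C)C)cc(=O)c23)OCCO1 | intermediate
30 | 1-[2,4-dihydroxy-6-(2-oxopropyl)phenyl]-4-(2-isopropyl-8-methoxy-4-oxo-4H-chromen-5-yl)butane-1,3-dione | CC(=O)Cc1cc(O)cc(O)c1C(=O)CC(=O)Cc1ccc(OC)c2oc(C(C)C)cc(=O)c12 | intermediate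
31 | 7-hydroxy-2-[(2-isopropyl-8-methoxy-4-oxo-4H-chromen-5-yl)methyl]-5-(2-oxopropyl)-4H-chromen-4-one | COc1ccc(Cc2cc(=O)c3c(CC(C)=O)cc(O)cc3o2)c2c(=O)cc(C(C)C)oc12 | target

## Step count and risks

Total step count: 17.
Longest linear sequence: 11 (steps 1, 2, 4, 5, 6, 7, 8, 9, 12, 16, 17).

**Steps most likely to fail**

**Step 16.**
- Cycloaddition onto an internal, β-alkyl-substituted ynone may be slower than thermal decay of the acyclic diene, which prefers the s-trans form and is prone to hydrolysis and silyl migration.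
- It may also be slower than conjugate addition of liberated methanol to the ynone, or than prototropic drift of the skipped ynone to an allenyl ketone.
- The fallback sets out from 20 and comes back at 31.
- Commercial dimedone is bis-silylated (Me3SiOTf, Et3N, Et2O, 0 °C) to 5,5-dimethyl-1,3-bis(trimethylsilyloxy)cyclohexa-1,3-diene F1. Its diene unit is locked s-cis and tolerates 140 °C.
- Heating 20 with F1 in o-xylene at 140 °C (Alder-Rickert reaction) should give the racemic bicyclo[2.2.2]octadiene adduct F2 with the same polarity-matched orientation.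
- F2 expels 2-methylpropene by retro-Diels-Alder reaction and leaves the resorcinol bis(trimethylsilyl) ether F3.
- THF-0.5 M aqueous HCl at rt removes the silyl groups first and the dioxolanes second. 30 therefore appears with both phenols free and closes to 31, and the ether cleavage of step 17 is not needed.

**Step 17.**
- The side-chain dioxolane may open before the methyl ether is cleaved, and Lewis-acid-driven aldol-type carbocyclisation between the two side chains of ring A can then follow (A-C3 onto the acetonyl carbonyl carbon, or the acetonyl CH2 onto A-C2).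
- The ether cleavage may also stay incomplete.
- Too strong an acid may dehydrate the peri pair of acetonyl group and C4 carbonyl to a dioxaphenalenium salt.
- The fallback sets out from 24 and 20 and comes back at 30, and hence 31. It replaces Lewis-acid dealkylation by neutral hydrogenolysis.
- NaOCH2Ph in THF converts 24 into 4,4-bis(benzyloxy)but-3-en-2-one F4.
- Silylation as in step 15 gives 1,1-bis(benzyloxy)-3-(trimethylsilyloxy)buta-1,3-diene F5.
- Cycloaddition with 20 as in step 16, now with loss of benzyl alcohol, gives the 2-benzyloxy-4-hydroxyaryl ketone F6.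
- H2 (1 atm), Pd/C, EtOAc, rt frees the C8a phenol and gives the 2,4-dihydroxyaryl ketone F7 with both dioxolanes intact.
- Pyridinium p-toluenesulfonate in aqueous acetone at 40 °C then opens the dioxolanes with the phenol already free, so chromone closure outruns carbocyclisation.

**Step 12.**
- The acetylide may attack chromone B at C4 or C2.
- It may also deprotonate next to the amide carbonyl, and β-elimination of the dioxolane would follow.
- The fallback sets out from 14 and 19 and comes back at 20. It replaces the hard nucleophile by a palladium-catalysed acylation.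
- LiOH in THF-H2O at rt gives 2-{2-[(2-isopropyl-8-methoxy-4-oxo-4H-chromen-5-yl)methyl]-1,3-dioxolan-2-yl}acetic acid F8.
- 1-Chloro-N,N,2-trimethylprop-1-en-1-amine in CH2Cl2 at 0 °C converts F8 under neutral conditions into the acid chloride F9.
- 19 is transmetalated with ZnCl2 in THF to the alkynylzinc chloride F10.
- Negishi acylation of F9 with F10 (Pd(PPh3)4 cat., THF, 0 °C) gives 20 without any reagent basic or nucleophilic enough to touch the chromone.

## Further compounds

F1 | step 16 | 5,5-dimethyl-1,3-bis(trimethylsilyloxy)cyclohexa-1,3-diene | CC1(C)CC(O[Si](C)(C)C)=CC(O[Si](C)(C)C)=C1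
F2 | step 16 | bicyclo[2.2.2]octa-2,5-diene adduct of 20 and F1 (racemic) | C[Si](C)(C)OC12CC(C)(C)C(C(O[Si](C)(C)C)=C1)C(CC3(C)OCCO3)=C2C(=O)CC1(Cc2ccc(OC)c3oc(C(C)C)cc(=O)c23)OCCO1
F3 | step 16 | 2,4-bis(trimethylsilyloxy)-6-[(2-methyl-1,3-dioxolan-2-yl)methyl]phenyl ketone (bis-dioxolane) | C[Si](C)(C)Oc1cc(O[Si](C)(C)C)c(C(=O)CC2(Cc3ccc(OC)c4oc(C(C)C)cc(=O)c34)OCCO2)c(CC2(C)OCCO2)c1
F4 | step 17 | 4,4-bis(benzyloxy)but-3-en-2-one | CC(=O)C=C(OCc1ccccc1)OCc1ccccc1
F5 | step 17 | 1,1-bis(benzyloxy)-3-(trimethylsilyloxy)buta-1,3-diene | C=C(O[Si](C)(C)C)C=C(OCc1ccccc1)OCc1ccccc1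
F6 | step 17 | 2-benzyloxy-4-hydroxy analogue of 29 | O=C(CC1(Cc2ccc(OC)c3oc(C(C)C)cc(=O)c23)OCCO1)c1c(OCc2ccccc2)cc(O)cc1CC1(C)OCCO1
F7 | step 17 | 2,4-dihydroxy analogue of 29 | O=C(CC1(Cc2ccc(OC)c3oc(C(C)C)cc(=O)c23)OCCO1)c1c(O)cc(O)cc1CC1(C)OCCO1
F8 | step 12 | 2-{2-[(2-isopropyl-8-methoxy-4-oxo-4H-chromen-5-yl)methyl]-1,3-dioxolan-2-yl}acetic acid | OC(=O)CC1(Cc2ccc(OC)c3oc(C(C)C)cc(=O)c23)OCCO1
F9 | step 12 | acid chloride of F8 | ClC(=O)CC1(Cc2ccc(OC)c3oc(C(C)C)cc(=O)c23)OCCO1
F10 | step 12 | [3-(2-methyl-1,3-dioxolan-2-yl)prop-1-yn-1-yl]zinc chloride | Cl[Zn]C#CCC1(C)OCCO1
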